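**Retrosynthetic overview**
- The only ring formed is the macrocycle. It is closed last at the ring B–ring C two-carbon bridge by intramolecular McMurry coupling of a dialdehyde, followed by hydrogenation and BBr3 demethylation.
- The ring C–O–ring D ether comes from Ullmann coupling of a ring D phenol with 3-bromo-4,5-dimethoxybenzaldehyde.
- The ring A–CH2CH2–ring D bridge (key C–C bond) comes from an intermolecular Perkin aldol-type condensation of 4-benzyloxyphenylacetic acid with a ring A aldehyde, then decarboxylation and hydrogenation.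
- The ring A–O–ring B ether comes from Ullmann coupling of isovanillin with methyl 3-bromobenzoate.
- Order of assembly: A–O–B ether, then A/D bridge, then C–O–D ether, then macrocycle; all four benzene rings are bought.

Assumption: the target (the constitution of marchantin A) has no stereocentre and a conformationally mobile macrocycle, so it is achiral and the route needs no stereocontrol.

**Step 1**
Reactants: 1 isovanillin (3-hydroxy-4-methoxybenzaldehyde); 2 methyl 3-bromobenzoate
Product: 3 methyl 3-(5-formyl-2-methoxyphenoxy)benzoate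
Conditions: CuI (10 mol %), N,N-dimethylglycine·HCl (30 mol %), Cs2CO3 (2 equiv), 1,4-dioxane, 95 °C, N2
Reagents that add atoms: none
Why: Ligand-accelerated Ullmann diaryl ether coupling of the phenoxide of 1 with an unhindered, electron-poor aryl bromide under monovalent-copper catalysis; the aldehyde and methyl ester tolerate Cs2CO3 in dry dioxane.

**Step 2**
Reactants: 3 methyl 3-(5-formyl-2-methoxyphenoxy)benzoate; 4 2-[4-(benzyloxy)phenyl]acetic acid
Product: 7 (2E)-2-[4-(benzyloxy)phenyl]-3-{4-methoxy-3-[3-(methoxycarbonyl)phenoxy]phenyl}prop-2-enoic acid, via arylacetic acetic anhydride 5 (not isolated), via acrylic acetic anhydride 6 (not isolated)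
Conditions: Ac2O, Et3N, 120 °C, 8 h; then H2O, 60 °C; dilute HCl; crystallise
Reagents that add atoms: none
Why: Perkin condensation (aldol-type): the enolate of mixed anhydride 5 adds to the non-enolisable aldehyde 3, acetylation and elimination give 6, and water frees the E acid (aryl groups cis), whose geometry does not matter because the alkene is hydrogenated later.

**Step 3**
Reactants: 7 (2E)-2-[4-(benzyloxy)phenyl]-3-{4-methoxy-3-[3-(methoxycarbonyl)phenoxy]phenyl}prop-2-enoic acid
Product: 8 methyl 3-(5-{(Z)-2-[4-(benzyloxy)phenyl]ethenyl}-2-methoxyphenoxy)benzoate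
Conditions: Cu powder, quinoline, 210–230 °C, N2, 2–3 h; dilute HCl wash to remove quinoline
Reagents that add atoms: none
Why: Copper-mediated protodecarboxylation of an α-arylcinnamic acid replaces CO2H by H with retention, giving mainly the Z-stilbene (any E isomer converges in step 4); ester, benzyl ether and diaryl ether are inert.

**Step 4**
Reactants: 8 methyl 3-(5-{(Z)-2-[4-(benzyloxy)phenyl]ethenyl}-2-methoxyphenoxy)benzoate
Product: 10 methyl 3-{5-[2-(4-hydroxyphenyl)ethyl]-2-methoxyphenoxy}benzoate, via benzyl ether bibenzyl 9 (not isolated)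
Conditions: H2 (1 atm), 10 % Pd/C, EtOAc–MeOH, rt
Reagents that add atoms: none
Why: Heterogeneous catalytic hydrogenation saturates the stilbene and then hydrogenolyses the O-benzyl ether in the same pot; the methyl ester and diaryl ether are untouched.

**Step 5**
Reactants: 10 methyl 3-{5-[2-(4-hydroxyphenyl)ethyl]-2-methoxyphenoxy}benzoate; 11 3-bromo-4,5-dimethoxybenzaldehyde
Product: 12 methyl 3-(5-{2-[4-(5-formyl-2,3-dimethoxyphenoxy)phenyl]ethyl}-2-methoxyphenoxy)benzoate
Conditions: CuI (15 mol %), N,N-dimethylglycine·HCl (45 mol %), Cs2CO3 (2 equiv), 1,4-dioxane, 105 °C, N2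
Reagents that add atoms: none
Why: Ullmann diaryl ether coupling: the unhindered para-alkylphenoxide of 10 is a good nucleophile for the ortho-methoxy aryl bromide, whose meta-formyl group aids oxidative addition; ester and aldehyde survive the anhydrous carbonate base.

**Step 6**
Reactants: 12 methyl 3-(5-{2-[4-(5-formyl-2,3-dimethoxyphenoxy)phenyl]ethyl}-2-methoxyphenoxy)benzoate
Product: 13 [3-(5-{2-[4-(5-(hydroxymethyl)-2,3-dimethoxyphenoxy)phenyl]ethyl}-2-methoxyphenoxy)phenyl]methanol
Conditions: LiAlH4, THF, 0 °C to rt; Fieser work-up (H2O, aq NaOH, H2O)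
Reagents that add atoms: none
Why: Hydride reduction with LiAlH4 takes both the ester and the aldehyde to benzylic alcohols, bringing the two termini to one oxidation level; aryl ethers are inert.

**Step 7**
Reactants: 13 [3-(5-{2-[4-(5-(hydroxymethyl)-2,3-dimethoxyphenoxy)phenyl]ethyl}-2-methoxyphenoxy)phenyl]methanol
Product: 14 3-(4-{2-[3-(3-formylphenoxy)-4-methoxyphenyl]ethyl}phenoxy)-4,5-dimethoxybenzaldehyde
Conditions: Dess–Martin periodinane (2.5 equiv), CH2Cl2, rt
Reagents that add atoms: none
Why: Dess–Martin oxidation converts both benzylic alcohols cleanly to aldehydes without over-oxidation or attack on the electron-rich rings.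

**Step 8**
Reactants: 14 3-(4-{2-[3-(3-formylphenoxy)-4-methoxyphenyl]ethyl}phenoxy)-4,5-dimethoxybenzaldehyde
Product: 16 macrocyclic stilbene (tri-O-methyl-didehydromarchantin A; Z/E mixture), via titanium pinacolate 15 (not isolated)
Conditions: TiCl4 (10 equiv), Zn dust (20 equiv), pyridine, THF, reflux; 14 added by syringe pump over 24 h (final ≤ 3 mM); aq K2CO3 quench
Reagents that add atoms: none
Why: Intramolecular McMurry reductive carbonyl coupling under high dilution: low-valent titanium joins the two aryl aldehydes to pinacolate 15 and deoxygenates it to the stilbene; the large ring is unstrained and the alkene geometry is irrelevant.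

**Step 9**
Reactants: 16 macrocyclic stilbene (Z/E mixture)
Product: 17 marchantin A tri-O-methyl ether
Conditions: H2 (1 atm), 10 % Pd/C, EtOAc, rt
Reagents that add atoms: none
Why: Catalytic hydrogenation reduces both alkene isomers to the same bibenzyl bridge; no other reducible group is present.

**Step 10**
Reactants: 17 marchantin A tri-O-methyl ether
Product: 19 marchantin A (target), via aryl bromoborate 18 (not isolated)
Conditions: BBr3 (8 equiv), CH2Cl2, −78 °C to rt; then ice–water
Reagents that add atoms: none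
Why: BBr3 ether cleavage (Lewis-acid complexation, then bromide attack at methyl) removes the three aryl methyl ethers via borate 18, which water hydrolyses; diaryl ethers are inert to BBr3 and no stereocentre is involved.

**Compound list**
1 | isovanillin (3-hydroxy-4-methoxybenzaldehyde) | COc1ccc(C=O)cc1O | starting material
2 | methyl 3-bromobenzoate | COC(=O)c1cccc(Br)c1 | starting material
3 | methyl 3-(5-formyl-2-methoxyphenoxy)benzoate | COC(=O)c1cccc(Oc2cc(C=O)ccc2OC)c1 | intermediate
4 | 2-[4-(benzyloxy)phenyl]acetic acid | OC(=O)Cc1ccc(OCc2ccccc2)cc1 | starting material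
5 | acetic 2-[4-(benzyloxy)phenyl]acetic anhydride (not isolated) | CC(=O)OC(=O)Cc1ccc(OCc2ccccc2)cc1 | intermediate
6 | mixed acetic anhydride of acid 7 (not isolated) | CC(=O)OC(=O)/C(=C/c1ccc(OC)c(Oc2cccc(c2)C(=O)OC)c1)c1ccc(OCc2ccccc2)cc1 | intermediate
7 | (2E)-2-[4-(benzyloxy)phenyl]-3-{4-methoxy-3-[3-(methoxycarbonyl)phenoxy]phenyl}prop-2-enoic acid | OC(=O)/C(=C/c1ccc(OC)c(Oc2cccc(c2)C(=O)OC)c1)c1ccc(OCc2ccccc2)cc1 | intermediate
8 | methyl 3-(5-{(Z)-2-[4-(benzyloxy)phenyl]ethenyl}-2-methoxyphenoxy)benzoate | COC(=O)c1cccc(Oc2cc(/C=C\c3ccc(OCc4ccccc4)cc3)ccc2OC)c1 | intermediate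
9 | methyl 3-(5-{2-[4-(benzyloxy)phenyl]ethyl}-2-methoxyphenoxy)benzoate (not isolated) | COC(=O)c1cccc(Oc2cc(CCc3ccc(OCc4ccccc4)cc3)ccc2OC)c1 | intermediate
10 | methyl 3-{5-[2-(4-hydroxyphenyl)ethyl]-2-methoxyphenoxy}benzoate | COC(=O)c1cccc(Oc2cc(CCc3ccc(O)cc3)ccc2OC)c1 | intermediate
11 | 3-bromo-4,5-dimethoxybenzaldehyde | COc1cc(C=O)cc(Br)c1OC | starting material
12 | methyl 3-(5-{2-[4-(5-formyl-2,3-dimethoxyphenoxy)phenyl]ethyl}-2-methoxyphenoxy)benzoate | COC(=O)c1cccc(Oc2cc(CCc3ccc(Oc4cc(C=O)cc(OC)c4OC)cc3)ccc2OC)c1 | intermediate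
13 | [3-(5-{2-[4-(5-(hydroxymethyl)-2,3-dimethoxyphenoxy)phenyl]ethyl}-2-methoxyphenoxy)phenyl]methanol | OCc1cccc(Oc2cc(CCc3ccc(Oc4cc(CO)cc(OC)c4OC)cc3)ccc2OC)c1 | intermediate
14 | 3-(4-{2-[3-(3-formylphenoxy)-4-methoxyphenyl]ethyl}phenoxy)-4,5-dimethoxybenzaldehyde | O=Cc1cccc(Oc2cc(CCc3ccc(Oc4cc(C=O)cc(OC)c4OC)cc3)ccc2OC)c1 | intermediate
15 | macrocyclic titanium pinacolate: the macrocycle of 17 with a CH(O–)–CH(O–) bridge between rings B and C, titanium-bound, drawn as the dianion, diastereomer mixture (not isolated) | COc1ccc2cc1Oc1cccc(c1)C([O-])C([O-])c1cc(OC)c(OC)c(c1)Oc1ccc(cc1)CC2 | intermediate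
16 | macrocyclic stilbene: the macrocycle of 17 with CH=CH in place of the ring B–ring C CH2CH2 bridge; Z/E mixture, geometry left open | COc1ccc2cc1Oc1cccc(c1)C=Cc1cc(OC)c(OC)c(c1)Oc1ccc(cc1)CC2 | intermediate
17 | marchantin A tri-O-methyl ether: ring A (1-OMe, 2-O–ring B, 4-CH2CH2–ring D), ring B (1,3-disubstituted), ring C (1-CH2CH2–ring B, 3,4-dimethoxy, 5-O–ring D), ring D (1,4-disubstituted) | COc1ccc2cc1Oc1cccc(c1)CCc1cc(OC)c(OC)c(c1)Oc1ccc(cc1)CC2 | intermediate
18 | aryl bromoborate of the target: ring A O–BBr2, ring C catechol as cyclic B-bromo dioxaborole (not isolated) | BrB(Br)Oc1ccc2cc1Oc1cccc(c1)CCc1cc3OB(Br)Oc3c(c1)Oc1ccc(cc1)CC2 | intermediate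
19 | marchantin A (achiral) | Oc1ccc2cc1Oc1cccc(c1)CCc1cc(O)c(O)c(c1)Oc1ccc(cc1)CC2 | target

**Totals**
Total step count: 10. Longest linear sequence: 10 steps (from 1 and 2 to 19).

**Three steps most likely to fail**

Step 8 (McMurry macrocyclisation; oligomerisation or pinacol arrest). The fallback sets out from dialdehyde 14. Double Wittig methylenation (Ph3PCH3Br, KOt-Bu, THF, 0 °C) gives the bis-styrene 5-ethenyl-1-(4-{2-[3-(3-ethenylphenoxy)-4-methoxyphenyl]ethyl}phenoxy)-2,3-dimethoxybenzene F5. Ring-closing metathesis with second-generation Grubbs catalyst (5 mol %, CH2Cl2, 40 °C, 1 mM) expels ethylene and returns to the route at macrocyclic stilbene 16 (mainly E), which is hydrogenated as in step 9.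

Step 3 (high-temperature Cu/quinoline decarboxylation; charring or low conversion). The fallback sets out from acid 7. Hydrogenation first (H2, Pd/C, EtOAc–MeOH) saturates the acrylic acid and removes the benzyl group, giving racemic 2-(4-hydroxyphenyl)-3-{4-methoxy-3-[3-(methoxycarbonyl)phenoxy]phenyl}propanoic acid F1. N-Hydroxypyridine-2-thione and DCC (CH2Cl2, dark, no DMAP so the phenol is not acylated) convert it to the 2-thioxopyridin-1(2H)-yl (Barton) ester F2. Photolysis with t-BuSH (Barton reductive radical decarboxylation via the secondary benzylic radical) removes the carboxyl and the transient stereocentre, returning to the route at phenol 10.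

Step 5 (Ullmann coupling onto the hindered ortho-methoxy bromide; slow coupling or hydrodebromination). The fallback sets out from bromide 11 and reverses the role of ring C. Miyaura borylation (B2pin2, PdCl2(dppf), KOAc, dioxane, 85 °C) gives 3,4-dimethoxy-5-(4,4,5,5-tetramethyl-1,3,2-dioxaborolan-2-yl)benzaldehyde F3. NaIO4/NH4OAc in acetone–water cleaves the pinacol ester to (5-formyl-2,3-dimethoxyphenyl)boronic acid F4. Chan–Lam oxidative coupling of F4 with phenol 10 (Cu(OAc)2, pyridine, 4 Å MS, CH2Cl2, air, rt) returns to the route at 12.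

**Further compounds**
F1 | step 3 | 2-(4-hydroxyphenyl)-3-{4-methoxy-3-[3-(methoxycarbonyl)phenoxy]phenyl}propanoic acid (racemic) | OC(=O)C(Cc1ccc(OC)c(Oc2cccc(c2)C(=O)OC)c1)c1ccc(O)cc1
F2 | step 3 | 2-thioxopyridin-1(2H)-yl 2-(4-hydroxyphenyl)-3-{4-methoxy-3-[3-(methoxycarbonyl)phenoxy]phenyl}propanoate (racemic Barton ester) | O=C(ON1C=CC=CC1=S)C(Cc1ccc(OC)c(Oc2cccc(c2)C(=O)OC)c1)c1ccc(O)cc1
F3 | step 5 | 3,4-dimethoxy-5-(4,4,5,5-tetramethyl-1,3,2-dioxaborolan-2-yl)benzaldehyde | COc1cc(C=O)cc(B2OC(C)(C)C(C)(C)O2)c1OC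
F4 | step 5 | (5-formyl-2,3-dimethoxyphenyl)boronic acid | COc1cc(C=O)cc(B(O)O)c1OC
F5 | step 8 | 5-ethenyl-1-(4-{2-[3-(3-ethenylphenoxy)-4-methoxyphenyl]ethyl}phenoxy)-2,3-dimethoxybenzene | C=Cc1cccc(Oc2cc(CCc3ccc(Oc4cc(C=C)cc(OC)c4OC)cc3)ccc2OC)c1
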